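**Plan**

Numbering (germacranolide): C1 carbinol, C2–C3, C4/C5 epoxide (C15 on C4), C6 lactone O–CH, C7, C8 tiglate carbon, C9=C10 (C14 on C10), C11 bearing C13H2OAc, C12 lactone carbonyl. Enabling feature: the butenolide's tetrasubstituted C7=C11 olefin with the acetoxymethyl group on C11 is the 1,3-transposed form of a C7 tertiary acetate beside a C11=C13 methylene, that is, of the Baylis–Hillman adduct between an O6 acrylate and a C7 ketone of the ten-membered ring.
Retrosynthetic cuts, in order: O–C13/O–C7 (acetate transposition), C7–C11 (γ-lactone, key), C1–C10 (ten-membered ring), the O8 and O6 acyl bonds, C5–C6, C9=C10.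
Forward: C6–C9 comes from methyl 3,4-O-isopropylidene-L-threonate, C10/C14 from an iodo-ylide, C1–C5/C15 from pent-4-yn-1-ol; the chain is joined at C5–C6 (step 10), the epoxide is made on the open chain (step 11), the carbocycle closes at C1–C10 (step 16) and the lactone last (step 22).
Stereochemistry: C8 from L-threonic acid; C6 by chelation control through the C7 ether, a relay centre that is later oxidised; C4/C5 by hydroxyl-directed epoxidation; C1 by CBS reduction; 9Z from the Wittig step, kept in the chromium coupling; C7 of the adduct is erased by the transposition.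

Key step: step 22

Remark: the C7 p-methoxybenzyl ether serves only to relay the C6 configuration and to keep O6, O7 and O8 apart; the single C7 epimer drawn for 30 and 31 stands for either carbinol epimer, since both give 32.

**Route**

Step 1
Reactants: 1 pent-4-yn-1-ol
Product: 3 (4E)-5-iodo-4-methylpent-4-en-1-ol, via alkenylalane 2 (not isolated)
Conditions: Me3Al (3 equiv), Cp2ZrCl2 (0.25 equiv), CH2Cl2, 0 °C to rt; then I2, THF, −30 to 0 °C
Reagents that add atoms: trimethylaluminium C[Al](C)C; iodine II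
Why: Negishi zirconium-catalysed carboalumination adds methyl and aluminium syn across the terminal alkyne with methyl on the internal carbon (C4), and iodinolysis of the alkenyl–Al bond with retention gives the E iodoalkene that later becomes the 4,5-olefin.

Step 2
Reactants: 3 (4E)-5-iodo-4-methylpent-4-en-1-ol
Product: 4 tert-butyl{[(4E)-5-iodo-4-methylpent-4-en-1-yl]oxy}dimethylsilane
Conditions: TBSCl, imidazole, DMF, rt
Reagents that add atoms: tert-butyldimethylsilyl chloride CC(C)(C)[Si](C)(C)Cl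
Why: Imidazole-promoted silylation of the primary alcohol gives a C1 ether that survives tert-butyllithium exchange and all steps up to 13.

Step 3
Reactants: 5 methyl 3,4-O-isopropylidene-L-threonate
Product: 6 methyl (2R)-2-[(tert-butyldimethylsilyl)oxy]-2-[(4S)-2,2-dimethyl-1,3-dioxolan-4-yl]acetate
Conditions: TBSCl, imidazole, DMF, rt
Reagents that add atoms: tert-butyldimethylsilyl chloride CC(C)(C)[Si](C)(C)Cl
Why: Silylation of the α-hydroxy ester touches no stereocentre (C8 comes from L-threonic acid) and puts on O8 the bulky, non-chelating group that step 10 needs.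

Step 4
Reactants: 6 methyl (2R)-2-[(tert-butyldimethylsilyl)oxy]-2-[(4S)-2,2-dimethyl-1,3-dioxolan-4-yl]acetate
Product: 7 (2R)-2-[(tert-butyldimethylsilyl)oxy]-2-[(4S)-2,2-dimethyl-1,3-dioxolan-4-yl]acetaldehyde
Conditions: i-Bu2AlH (1.1 equiv), CH2Cl2, −78 °C; MeOH, aq. Rochelle salt
Reagents that add atoms: none
Why: DIBAL half-reduction of the ester stops at the aluminium hemiacetal at −78 °C and gives the α-silyloxy aldehyde on work-up, which is used at once to avoid epimerisation at C8.

Step 5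
Reactants: 7 (2R)-2-[(tert-butyldimethylsilyl)oxy]-2-[(4S)-2,2-dimethyl-1,3-dioxolan-4-yl]acetaldehyde
Product: 8 (4S)-4-[(1S,2Z)-1-[(tert-butyldimethylsilyl)oxy]-3-iodobut-2-en-1-yl]-2,2-dimethyl-1,3-dioxolane
Conditions: EtPPh3I, n-BuLi, THF, rt; I2, −78 °C; NaN(SiMe3)2, −20 °C; then 7, −78 °C
Reagents that add atoms: ethyltriphenylphosphonium iodide CC[P+](c1ccccc1)(c1ccccc1)c1ccccc1.[I-]; iodine II
Why: Stork–Zhao-type Wittig olefination, in which the non-stabilised α-iodo ylide Ph3P=C(I)CH3 reacts through the kinetically preferred cis-oxaphosphetane and gives the Z 2-iodoalkene with iodine cis to C8, which is the 9Z geometry of the target.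

Step 6
Reactants: 8 (4S)-4-[(1S,2Z)-1-[(tert-butyldimethylsilyl)oxy]-3-iodobut-2-en-1-yl]-2,2-dimethyl-1,3-dioxolane
Product: 9 (2S,3S,4Z)-3-[(tert-butyldimethylsilyl)oxy]-5-iodohex-4-ene-1,2-diol
Conditions: AcOH/H2O (4:1), rt
Reagents that add atoms: none
Why: Acid-catalysed acetal hydrolysis removes the terminal acetonide much faster than it attacks the hindered secondary silyl ether.

Step 7
Reactants: 9 (2S,3S,4Z)-3-[(tert-butyldimethylsilyl)oxy]-5-iodohex-4-ene-1,2-diol
Product: 10 (4S)-4-[(1S,2Z)-1-[(tert-butyldimethylsilyl)oxy]-3-iodobut-2-en-1-yl]-2-(4-methoxyphenyl)-1,3-dioxolane (both C2 epimers)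
Conditions: 4-MeOC6H4CH(OMe)2, pyridinium p-toluenesulfonate (cat.), CH2Cl2, rt
Reagents that add atoms: 4-methoxybenzaldehyde dimethyl acetal COc1ccc(C(OC)OC)cc1
Why: Acid-catalysed transacetalisation gives the five-membered p-methoxybenzylidene acetal, whose new acetal centre forms as a mixture that converges in step 8.

Step 8
Reactants: 10 (4S)-4-[(1S,2Z)-1-[(tert-butyldimethylsilyl)oxy]-3-iodobut-2-en-1-yl]-2-(4-methoxyphenyl)-1,3-dioxolane
Product: 11 (2S,3S,4Z)-3-[(tert-butyldimethylsilyl)oxy]-5-iodo-2-[(4-methoxybenzyl)oxy]hex-4-en-1-ol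
Conditions: i-Bu2AlH (3 equiv), CH2Cl2, −78 to 0 °C
Reagents that add atoms: none
Why: Reductive acetal opening with DIBAL, in which aluminium coordinates the less hindered primary oxygen O6, that C–O bond breaks and hydride is delivered to the oxocarbenium ion, leaving the PMB ether on the secondary O7 and freeing the C6 hydroxyl.

Step 9
Reactants: 11 (2S,3S,4Z)-3-[(tert-butyldimethylsilyl)oxy]-5-iodo-2-[(4-methoxybenzyl)oxy]hex-4-en-1-ol
Product: 12 (2R,3S,4Z)-3-[(tert-butyldimethylsilyl)oxy]-5-iodo-2-[(4-methoxybenzyl)oxy]hex-4-enal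
Conditions: Dess–Martin periodinane, NaHCO3, CH2Cl2, 0 °C to rt
Reagents that add atoms: none
Why: Buffered Dess–Martin oxidation converts the primary alcohol into the α-alkoxy aldehyde under neutral conditions, so that C7 is not epimerised and the β-silyloxy group is not eliminated; the aldehyde is used crude.

Step 10
Reactants: 4 tert-butyl{[(4E)-5-iodo-4-methylpent-4-en-1-yl]oxy}dimethylsilane; 12 (2R,3S,4Z)-3-[(tert-butyldimethylsilyl)oxy]-5-iodo-2-[(4-methoxybenzyl)oxy]hex-4-enal
Product: 15 (2Z,4S,5S,6R,7E)-4,11-bis[(tert-butyldimethylsilyl)oxy]-2-iodo-5-[(4-methoxybenzyl)oxy]-8-methylundeca-2,7-dien-6-ol, via alkenyllithium 13 (not isolated), via alkenylmagnesium bromide 14 (not isolated)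
Conditions: 4, t-BuLi (2 equiv), Et2O, −78 °C; MgBr2·OEt2, −78 to −20 °C; then 12, CH2Cl2, −78 °C
Reagents that add atoms: none
Why: Iodine–lithium exchange and transmetalation give an alkenylmagnesium bromide that adds under Cram-chelate control, with magnesium bridging the aldehyde oxygen and the O7 PMB ether while the O8 silyl ether does not chelate, so that attack on the face away from C8 gives the 6,7-syn (6R) alcohol with the E olefin retained.

Step 11
Reactants: 15 (2Z,4S,5S,6R,7E)-4,11-bis[(tert-butyldimethylsilyl)oxy]-2-iodo-5-[(4-methoxybenzyl)oxy]-8-methylundeca-2,7-dien-6-ol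
Product: 16 (1S,2S,3S,4Z)-3-[(tert-butyldimethylsilyl)oxy]-1-[(2R,3R)-3-{3-[(tert-butyldimethylsilyl)oxy]propyl}-3-methyloxiran-2-yl]-5-iodo-2-[(4-methoxybenzyl)oxy]hex-4-en-1-ol
Conditions: mCPBA, NaHCO3, CH2Cl2, 0 °C
Reagents that add atoms: 3-chloroperoxybenzoic acid OOC(=O)c1cccc(Cl)c1
Why: Hydroxyl-directed (Henbest-type) peracid epoxidation, in which 1,3-allylic strain between the C4 methyl group (cis to C6) and the C6 substituents fixes the C6–H bond in the olefin plane, so the hydrogen-bonded peracid is delivered to one face and the threo (4R,5R) epoxy alcohol results, while the iodoalkene is deactivated and has no directing hydroxyl.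

Step 12
Reactants: 16 epoxy alcohol (as named in step 11); 17 acryloyl chloride
Product: 18 (1S,2S,3S,4Z)-3-[(tert-butyldimethylsilyl)oxy]-1-[(2R,3R)-3-{3-[(tert-butyldimethylsilyl)oxy]propyl}-3-methyloxiran-2-yl]-5-iodo-2-[(4-methoxybenzyl)oxy]hex-4-en-1-yl prop-2-enoate
Conditions: i-Pr2NEt, 4-(dimethylamino)pyridine (cat.), CH2Cl2, −20 to 0 °C
Reagents that add atoms: none
Why: O-Acylation of the secondary alcohol with the acid chloride and a hindered amine base puts the Baylis–Hillman donor on O6 and at the same time masks this hydroxyl for the following steps.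

Step 13
Reactants: 18 bis-silyl acrylate (as named in step 12)
Product: 19 (1S,2R,3S,4Z)-3-hydroxy-1-[(2R,3R)-3-(3-hydroxypropyl)-3-methyloxiran-2-yl]-5-iodo-2-[(4-methoxybenzyl)oxy]hex-4-en-1-yl prop-2-enoate
Conditions: Bu4NF, AcOH (1:1), THF, 0 °C to rt
Reagents that add atoms: none
Why: Fluoride-induced cleavage of both silyl ethers, buffered with acetic acid so that the medium stays near neutral, the acrylate does not migrate and the free O8 hydroxyl does not open the epoxide.

Step 14
Reactants: 19 diol acrylate (as named in step 13)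
Product: 20 (1S,2R,3S,4Z)-3-hydroxy-5-iodo-2-[(4-methoxybenzyl)oxy]-1-[(2R,3R)-3-methyl-3-(3-oxopropyl)oxiran-2-yl]hex-4-en-1-yl prop-2-enoate
Conditions: 2,2,6,6-tetramethylpiperidin-1-oxyl (TEMPO, cat.), PhI(OAc)2, CH2Cl2, rt
Reagents that add atoms: none
Why: Oxoammonium-mediated (TEMPO/PhI(OAc)2) oxidation is selective for the unhindered primary C1 alcohol over the hindered secondary allylic C8 alcohol and stops at the aldehyde.

Step 15
Reactants: 20 hydroxy aldehyde (as named in step 14); 21 tiglic acid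
Product: 23 (2Z,4S,5R,6S)-2-iodo-5-[(4-methoxybenzyl)oxy]-6-[(2R,3R)-3-methyl-3-(3-oxopropyl)oxiran-2-yl]-6-(prop-2-enoyloxy)hex-2-en-4-yl (2E)-2-methylbut-2-enoate, via tigloyl 2,4,6-trichlorobenzoyl anhydride 22 (not isolated)
Conditions: 21, 2,4,6-Cl3C6H2COCl, Et3N, toluene, rt; then 20, 4-(dimethylamino)pyridine, rt
Reagents that add atoms: none
Why: Yamaguchi esterification, in which the mixed anhydride of tiglic acid acylates the hindered secondary allylic alcohol under DMAP catalysis without touching the aldehyde, the E tiglate being the stable double-bond isomer.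

Step 16
Reactants: 23 open-chain iodo aldehyde (as named in step 15)
Product: 24 ten-membered carbocycle, target numbering (4R,5R,6S,7R,8S,9Z)-6-(acryloyloxy)-4,5-epoxy-1-hydroxy-7-[(4-methoxybenzyl)oxy]-4,10-dimethyl-8-(tigloyloxy)cyclodec-9-ene, both C1 epimers
Conditions: CrCl2 (10 equiv), NiCl2 (2 mol %), degassed DMSO, rt, syringe-pump addition to 0.002 M
Reagents that add atoms: none
Why: Nozaki–Hiyama–Kishi reaction, in which zerovalent nickel inserts into the C10–I bond with retention, the alkenyl group passes to trivalent chromium and adds chemoselectively to the C1 aldehyde under high dilution, closing the ten-membered carbocycle with the 9Z olefin intact; C1 forms as an epimer mixture that steps 17 and 18 correct.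

Step 17
Reactants: 24 macrocyclic allylic alcohols (both C1 epimers)
Product: 25 macrocyclic enone, target numbering (4R,5R,6S,7R,8S,9Z)-6-(acryloyloxy)-4,5-epoxy-7-[(4-methoxybenzyl)oxy]-4,10-dimethyl-1-oxo-8-(tigloyloxy)cyclodec-9-ene
Conditions: Dess–Martin periodinane, NaHCO3, CH2Cl2, 0 °C to rt
Reagents that add atoms: none
Why: Dess–Martin oxidation of both allylic alcohol epimers gives one Z enone and so removes the uncontrolled C1 centre.

Step 18
Reactants: 25 macrocyclic enone
Product: 26 (1S)-allylic alcohol, target numbering (1S,4R,5R,6S,7R,8S,9Z)-6-(acryloyloxy)-4,5-epoxy-1-hydroxy-7-[(4-methoxybenzyl)oxy]-4,10-dimethyl-8-(tigloyloxy)cyclodec-9-ene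
Conditions: (R)-1-methyl-3,3-diphenyltetrahydro-1H,3H-pyrrolo[1,2-c][1,3,2]oxazaborole [(R)-Me-CBS, 0.5 equiv], catecholborane (2 equiv), toluene, −78 °C
Reagents that add atoms: none
Why: Corey–Bakshi–Shibata reduction, in which the ketone binds to the oxazaborolidine with the α-methylalkenyl carbon C10 as the large and C2 as the small substituent and the (R)-catalyst delivers hydride to give the (1S) allylic alcohol, while catecholborane at −78 °C leaves esters, epoxide and olefins alone.

Step 19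
Reactants: 26 (1S)-allylic alcohol
Product: 27 C1 silyl ether, target numbering (1S,4R,5R,6S,7R,8S,9Z)-6-(acryloyloxy)-1-[(tert-butyldimethylsilyl)oxy]-4,5-epoxy-7-[(4-methoxybenzyl)oxy]-4,10-dimethyl-8-(tigloyloxy)cyclodec-9-ene
Conditions: TBSCl, imidazole, DMF, rt to 40 °C
Reagents that add atoms: tert-butyldimethylsilyl chloride CC(C)(C)[Si](C)(C)Cl
Why: Imidazole-promoted silylation of the secondary allylic alcohol under non-acidic conditions that do not disturb the epoxide.

Step 20
Reactants: 27 C1 silyl ether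
Product: 28 C7 alcohol, target numbering (1S,4R,5R,6S,7R,8S,9Z)-6-(acryloyloxy)-1-[(tert-butyldimethylsilyl)oxy]-4,5-epoxy-7-hydroxy-4,10-dimethyl-8-(tigloyloxy)cyclodec-9-ene
Conditions: 2,3-dichloro-5,6-dicyano-1,4-benzoquinone (DDQ), CH2Cl2/pH 7 buffer (10:1), 0 °C
Reagents that add atoms: none
Why: Oxidative cleavage of the p-methoxybenzyl ether by DDQ (benzylic hydride abstraction, then hydrolysis of the oxocarbenium ion) frees only the C7 hydroxyl in a buffered two-phase medium in which acyl migration from O6 or O8 is slow.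

Step 21
Reactants: 28 C7 alcohol
Product: 29 macrocyclic C7 ketone O6 acrylate, target numbering (1S,4R,5R,6R,8S,9Z)-6-(acryloyloxy)-1-[(tert-butyldimethylsilyl)oxy]-4,5-epoxy-4,10-dimethyl-7-oxo-8-(tigloyloxy)cyclodec-9-ene
Conditions: Dess–Martin periodinane, NaHCO3, CH2Cl2, 0 °C to rt
Reagents that add atoms: none
Why: Dess–Martin oxidation of the secondary alcohol flanked by two acyloxy carbons gives the ketone under neutral buffered conditions that avoid enolisation toward C6 or C8; the relay stereocentre at C7 disappears here.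

Step 22
Reactants: 29 macrocyclic C7 ketone O6 acrylate
Product: 30 (1S,4R,5R,6R,7S,8S,9Z)-1-[(tert-butyldimethylsilyl)oxy]-4,5-epoxy-7-hydroxy-8-(tigloyloxy)germacra-9,11(13)-dien-12,6-olide
Conditions: PBu3 (0.5 equiv), t-BuOH/THF (1:1), rt
Reagents that add atoms: none
Why: PBu3 adds to the unsubstituted β-carbon C13 of the acrylate to give a phosphonium ester enolate whose α-carbon C11 attacks the C7 ketone in an intramolecular aldol step, after which proton transfer from C11 and β-elimination of the phosphine release the α-methylene β-hydroxy lactone and the catalyst. The closest known reaction type is the phosphine-catalysed intramolecular Morita–Baylis–Hillman cyclisation, of which ketone acceptors are the less common case. The γ-lactone (O6–C12–C11–C7–C6) closes by a 5-exo-trig attack on the carbonyl with the enolate double bond inside the forming ring, the same geometry that operates in butenolide-forming intramolecular Horner–Wadsworth–Emmons reactions of α-acyloxy ketones. The new C7 carbinol forms on whichever ketone face the macrocycle offers to the O6-tethered enolate (drawn with the hydroxyl anti to H-6) and needs no control, because step 24 turns C7 into an sp2 carbon. The step needs chemoselective activation of the acrylate and C–C bond formation that outruns enolisation of the ketone: the acrylate is the only acceptor with a free β-position (the tiglate is α,β-disubstituted), the ketone is made strongly electrophilic by its two α-acyloxy groups and lies five atoms from C11, and the weakly basic phosphine in a protic medium should leave C6, C8, the epoxide and the O8 ester untouched.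

Step 23
Reactants: 30 Baylis–Hillman lactone (as named in step 22)
Product: 31 (1S,4R,5R,6R,7S,8S,9Z)-7-acetoxy-1-[(tert-butyldimethylsilyl)oxy]-4,5-epoxy-8-(tigloyloxy)germacra-9,11(13)-dien-12,6-olide
Conditions: Ac2O (excess), Et3N, 4-(dimethylamino)pyridine (1 equiv), CH2Cl2, rt to 35 °C
Reagents that add atoms: acetic anhydride CC(=O)OC(C)=O
Why: DMAP-catalysed acetylation of the tertiary allylic alcohol, in which excess anhydride traps the alkoxide faster than the reverse aldol can occur.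

Step 24
Reactants: 31 tertiary allylic acetate (as named in step 23)
Product: 32 (1S,4R,5R,6S,8S,9Z)-13-acetoxy-1-[(tert-butyldimethylsilyl)oxy]-4,5-epoxy-8-(tigloyloxy)germacra-7(11),9-dien-12,6-olide
Conditions: 1,4-diazabicyclo[2.2.2]octane (DABCO, 0.3 equiv), THF, 50 °C
Reagents that add atoms: none
Why: Amine-catalysed SN2'–SN2' transposition of a Baylis–Hillman acetate, in which DABCO adds to C13 and expels the C7 acetate, acetate returns at C13 and releases the catalyst, giving the thermodynamically preferred primary acetate with the tetrasubstituted, lactone-conjugated C7=C11 olefin and erasing the C7 stereocentre.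

Step 25
Reactants: 32 silylated butenolide (as named in step 24)
Product: 33 CNP0222387.1, (1S,4R,5R,6S,8S,9Z)-13-acetoxy-4,5-epoxy-1-hydroxy-8-(tigloyloxy)germacra-7(11),9-dien-12,6-olide
Conditions: Bu4NF, AcOH (1:1), THF, 0 °C to rt
Reagents that add atoms: none
Why: Fluoride-induced desilylation buffered with acetic acid frees the C1 hydroxyl without base-induced loss or migration of the allylic acetate, γ-deprotonation of the butenolide or acid-induced opening of the epoxide.

**Compound list**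

1 | pent-4-yn-1-ol | C#CCCCO | starting material
2 | dimethyl[(1E)-5-[(dimethylalumanyl)oxy]-2-methylpent-1-en-1-yl]alumane | C[Al](C)/C=C(\C)CCCO[Al](C)C | intermediate (not isolated)
3 | (4E)-5-iodo-4-methylpent-4-en-1-ol | I/C=C(\C)CCCO | intermediate
4 | tert-butyl{[(4E)-5-iodo-4-methylpent-4-en-1-yl]oxy}dimethylsilane | I/C=C(\C)CCCO[Si](C)(C)C(C)(C)C | intermediate
5 | methyl 3,4-O-isopropylidene-L-threonate, methyl (2R)-2-[(4S)-2,2-dimethyl-1,3-dioxolan-4-yl]-2-hydroxyacetate | COC(=O)[C@H](O)[C@@H]1COC(C)(C)O1 | starting material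
6 | methyl (2R)-2-[(tert-butyldimethylsilyl)oxy]-2-[(4S)-2,2-dimethyl-1,3-dioxolan-4-yl]acetate | COC(=O)[C@H](O[Si](C)(C)C(C)(C)C)[C@@H]1COC(C)(C)O1 | intermediate
7 | (2R)-2-[(tert-butyldimethylsilyl)oxy]-2-[(4S)-2,2-dimethyl-1,3-dioxolan-4-yl]acetaldehyde | O=C[C@H](O[Si](C)(C)C(C)(C)C)[C@@H]1COC(C)(C)O1 | intermediate
8 | (4S)-4-[(1S,2Z)-1-[(tert-butyldimethylsilyl)oxy]-3-iodobut-2-en-1-yl]-2,2-dimethyl-1,3-dioxolane | C/C(I)=C/[C@H](O[Si](C)(C)C(C)(C)C)[C@@H]1COC(C)(C)O1 | intermediate
9 | (2S,3S,4Z)-3-[(tert-butyldimethylsilyl)oxy]-5-iodohex-4-ene-1,2-diol | C/C(I)=C/[C@H](O[Si](C)(C)C(C)(C)C)[C@@H](O)CO | intermediate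
10 | (4S)-4-[(1S,2Z)-1-[(tert-butyldimethylsilyl)oxy]-3-iodobut-2-en-1-yl]-2-(4-methoxyphenyl)-1,3-dioxolane, both C2 epimers | C/C(I)=C/[C@H](O[Si](C)(C)C(C)(C)C)[C@@H]1COC(c2ccc(OC)cc2)O1 | intermediate
11 | (2S,3S,4Z)-3-[(tert-butyldimethylsilyl)oxy]-5-iodo-2-[(4-methoxybenzyl)oxy]hex-4-en-1-ol | C/C(I)=C/[C@H](O[Si](C)(C)C(C)(C)C)[C@@H](OCc1ccc(OC)cc1)CO | intermediate
12 | (2R,3S,4Z)-3-[(tert-butyldimethylsilyl)oxy]-5-iodo-2-[(4-methoxybenzyl)oxy]hex-4-enal | C/C(I)=C/[C@H](O[Si](C)(C)C(C)(C)C)[C@@H](OCc1ccc(OC)cc1)C=O | intermediate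
13 | [(1E)-5-[(tert-butyldimethylsilyl)oxy]-2-methylpent-1-en-1-yl]lithium | [Li]/C=C(\C)CCCO[Si](C)(C)C(C)(C)C | intermediate (not isolated)
14 | [(1E)-5-[(tert-butyldimethylsilyl)oxy]-2-methylpent-1-en-1-yl]magnesium bromide | Br[Mg]/C=C(\C)CCCO[Si](C)(C)C(C)(C)C | intermediate (not isolated)
15 | (2Z,4S,5S,6R,7E)-4,11-bis[(tert-butyldimethylsilyl)oxy]-2-iodo-5-[(4-methoxybenzyl)oxy]-8-methylundeca-2,7-dien-6-ol (target numbering 4E,6R,7S,8S,9Z) | C/C(I)=C/[C@H](O[Si](C)(C)C(C)(C)C)[C@@H](OCc1ccc(OC)cc1)[C@H](O)/C=C(\C)CCCO[Si](C)(C)C(C)(C)C | intermediate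
16 | (1S,2S,3S,4Z)-3-[(tert-butyldimethylsilyl)oxy]-1-[(2R,3R)-3-{3-[(tert-butyldimethylsilyl)oxy]propyl}-3-methyloxiran-2-yl]-5-iodo-2-[(4-methoxybenzyl)oxy]hex-4-en-1-ol (target numbering 4R,5R,6S,7S,8S) | C/C(I)=C/[C@H](O[Si](C)(C)C(C)(C)C)[C@@H](OCc1ccc(OC)cc1)[C@H](O)[C@H]1O[C@]1(C)CCCO[Si](C)(C)C(C)(C)C | intermediate
17 | acryloyl chloride (prop-2-enoyl chloride) | C=CC(=O)Cl | starting material
18 | (1S,2S,3S,4Z)-3-[(tert-butyldimethylsilyl)oxy]-1-[(2R,3R)-3-{3-[(tert-butyldimethylsilyl)oxy]propyl}-3-methyloxiran-2-yl]-5-iodo-2-[(4-methoxybenzyl)oxy]hex-4-en-1-yl prop-2-enoate | C/C(I)=C/[C@H](O[Si](C)(C)C(C)(C)C)[C@@H](OCc1ccc(OC)cc1)[C@H](OC(=O)C=C)[C@H]1O[C@]1(C)CCCO[Si](C)(C)C(C)(C)C | intermediate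
19 | (1S,2R,3S,4Z)-3-hydroxy-1-[(2R,3R)-3-(3-hydroxypropyl)-3-methyloxiran-2-yl]-5-iodo-2-[(4-methoxybenzyl)oxy]hex-4-en-1-yl prop-2-enoate | C/C(I)=C/[C@H](O)[C@@H](OCc1ccc(OC)cc1)[C@H](OC(=O)C=C)[C@H]1O[C@]1(C)CCCO | intermediate
20 | (1S,2R,3S,4Z)-3-hydroxy-5-iodo-2-[(4-methoxybenzyl)oxy]-1-[(2R,3R)-3-methyl-3-(3-oxopropyl)oxiran-2-yl]hex-4-en-1-yl prop-2-enoate | C/C(I)=C/[C@H](O)[C@@H](OCc1ccc(OC)cc1)[C@H](OC(=O)C=C)[C@H]1O[C@]1(C)CCC=O | intermediate
21 | tiglic acid, (2E)-2-methylbut-2-enoic acid | C/C=C(\C)C(=O)O | starting material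
22 | (2E)-2-methylbut-2-enoic 2,4,6-trichlorobenzoic anhydride | C/C=C(\C)C(=O)OC(=O)c1c(Cl)cc(Cl)cc1Cl | intermediate (not isolated)
23 | (2Z,4S,5R,6S)-2-iodo-5-[(4-methoxybenzyl)oxy]-6-[(2R,3R)-3-methyl-3-(3-oxopropyl)oxiran-2-yl]-6-(prop-2-enoyloxy)hex-2-en-4-yl (2E)-2-methylbut-2-enoate (target numbering 4R,5R,6S,7R,8S,9Z) | C/C(I)=C/[C@H](OC(=O)/C(C)=C/C)[C@@H](OCc1ccc(OC)cc1)[C@H](OC(=O)C=C)[C@H]1O[C@]1(C)CCC=O | intermediate
24 | target numbering (4R,5R,6S,7R,8S,9Z)-6-(acryloyloxy)-4,5-epoxy-1-hydroxy-7-[(4-methoxybenzyl)oxy]-4,10-dimethyl-8-(tigloyloxy)cyclodec-9-ene, both C1 epimers | C/C=C(\C)C(=O)O[C@H]1/C=C(/C)C(O)CC[C@@]2(C)O[C@@H]2[C@@H](OC(=O)C=C)[C@@H]1OCc3ccc(OC)cc3 | intermediate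
25 | target numbering (4R,5R,6S,7R,8S,9Z)-6-(acryloyloxy)-4,5-epoxy-7-[(4-methoxybenzyl)oxy]-4,10-dimethyl-1-oxo-8-(tigloyloxy)cyclodec-9-ene | C/C=C(\C)C(=O)O[C@H]1/C=C(/C)C(=O)CC[C@@]2(C)O[C@@H]2[C@@H](OC(=O)C=C)[C@@H]1OCc3ccc(OC)cc3 | intermediate
26 | target numbering (1S,4R,5R,6S,7R,8S,9Z)-6-(acryloyloxy)-4,5-epoxy-1-hydroxy-7-[(4-methoxybenzyl)oxy]-4,10-dimethyl-8-(tigloyloxy)cyclodec-9-ene | C/C=C(\C)C(=O)O[C@H]1/C=C(/C)[C@@H](O)CC[C@@]2(C)O[C@@H]2[C@@H](OC(=O)C=C)[C@@H]1OCc3ccc(OC)cc3 | intermediate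
27 | target numbering (1S,4R,5R,6S,7R,8S,9Z)-6-(acryloyloxy)-1-[(tert-butyldimethylsilyl)oxy]-4,5-epoxy-7-[(4-methoxybenzyl)oxy]-4,10-dimethyl-8-(tigloyloxy)cyclodec-9-ene | C/C=C(\C)C(=O)O[C@H]1/C=C(/C)[C@@H](O[Si](C)(C)C(C)(C)C)CC[C@@]2(C)O[C@@H]2[C@@H](OC(=O)C=C)[C@@H]1OCc3ccc(OC)cc3 | intermediate
28 | target numbering (1S,4R,5R,6S,7R,8S,9Z)-6-(acryloyloxy)-1-[(tert-butyldimethylsilyl)oxy]-4,5-epoxy-7-hydroxy-4,10-dimethyl-8-(tigloyloxy)cyclodec-9-ene | C/C=C(\C)C(=O)O[C@H]1/C=C(/C)[C@@H](O[Si](C)(C)C(C)(C)C)CC[C@@]2(C)O[C@@H]2[C@@H](OC(=O)C=C)[C@@H]1O | intermediate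
29 | target numbering (1S,4R,5R,6R,8S,9Z)-6-(acryloyloxy)-1-[(tert-butyldimethylsilyl)oxy]-4,5-epoxy-4,10-dimethyl-7-oxo-8-(tigloyloxy)cyclodec-9-ene (key-step precursor) | C/C=C(\C)C(=O)O[C@H]1/C=C(/C)[C@@H](O[Si](C)(C)C(C)(C)C)CC[C@@]2(C)O[C@@H]2[C@@H](OC(=O)C=C)C1=O | intermediate
30 | (1S,4R,5R,6R,7S,8S,9Z)-1-[(tert-butyldimethylsilyl)oxy]-4,5-epoxy-7-hydroxy-8-(tigloyloxy)germacra-9,11(13)-dien-12,6-olide (key-step product) | C/C=C(\C)C(=O)O[C@H]1/C=C(/C)[C@@H](O[Si](C)(C)C(C)(C)C)CC[C@@]2(C)O[C@@H]2[C@H]2OC(=O)C(=C)[C@]12O | intermediate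
31 | (1S,4R,5R,6R,7S,8S,9Z)-7-acetoxy-1-[(tert-butyldimethylsilyl)oxy]-4,5-epoxy-8-(tigloyloxy)germacra-9,11(13)-dien-12,6-olide | C/C=C(\C)C(=O)O[C@H]1/C=C(/C)[C@@H](O[Si](C)(C)C(C)(C)C)CC[C@@]2(C)O[C@@H]2[C@H]2OC(=O)C(=C)[C@]12OC(C)=O | intermediate
32 | (1S,4R,5R,6S,8S,9Z)-13-acetoxy-1-[(tert-butyldimethylsilyl)oxy]-4,5-epoxy-8-(tigloyloxy)germacra-7(11),9-dien-12,6-olide | C/C=C(\C)C(=O)O[C@H]1/C=C(/C)[C@@H](O[Si](C)(C)C(C)(C)C)CC[C@@]2(C)O[C@@H]2[C@H]2OC(=O)C(COC(C)=O)=C12 | intermediate
33 | CNP0222387.1, (1S,4R,5R,6S,8S,9Z)-13-acetoxy-4,5-epoxy-1-hydroxy-8-(tigloyloxy)germacra-7(11),9-dien-12,6-olide | C/C=C(\C)C(=O)O[C@H]1/C=C(/C)[C@@H](O)CC[C@@]2(C)O[C@@H]2[C@H]2OC(=O)C(COC(C)=O)=C12 | target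

**Totals and risks**

Total step count: 25. Longest linear sequence: 23 steps (5 to 33, steps 3–25); steps 1–2 make the C1–C5 fragment that enters at step 10.

The three steps most likely to fail:

Step 22 (lactone annulation). The conjugate addition and aldol closure may be slow, so that enolisation of the bis(acyloxy) ketone (epimerisation at C6 or C8, acyl migration) or phosphine-induced oligomerisation of the acrylate competes. The fallback replaces the catalytic cycle by a stoichiometric Michael–aldol sequence followed by oxidative elimination. It sets out from 29: thiophenol with a catalytic amount of lithium thiophenolate (THF, −78 to −40 °C) should add to the acrylate, the ester enolate should close onto the C7 ketone and thiophenol should protonate the alkoxide, giving the α-(phenylthiomethyl) β-hydroxy lactone F1. Oxidation with mCPBA at −78 °C would give the sulfoxide F2, and thermal syn-elimination (toluene, 80 °C, CaCO3) would bring the route back to 30.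

Step 16 (ten-membered ring closure). Intermolecular coupling to oligomers, protodeiodination of the alkenylchromium species, or attack of low-valent metal on the acrylate may outrun the slow medium-ring closure. The fallback forms the same C1–C10 bond as an acylation instead of a carbonyl addition. It sets out from 23: exchange of iodine for tin with (Me3Sn)2 and catalytic Pd(PPh3)4 (toluene, 60 °C) would give the trimethylstannyl aldehyde F3. Pinnick oxidation (NaClO2, NaH2PO4, 2-methylbut-2-ene, t-BuOH/H2O) would give the trimethylstannyl carboxylic acid F4. 1-Chloro-N,N,2-trimethylprop-1-en-1-amine would convert it into the acid chloride F5 (not isolated), and an intramolecular Stille ketone synthesis (Pd2(dba)3, P(2-furyl)3, toluene, high dilution, 60 °C) would close the ring directly to enone 25, so that step 17 is no longer needed.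

Step 24 (acetate transposition). The acetate shift may stay incomplete, with loss of acetic acid toward C8 or C6 competing, or with reverse aldol cleavage already eroding the material during the forcing acetylation of step 23. The fallback moves the oxygen function by way of a halide and bypasses 31. It sets out from 30: N-bromosuccinimide and Me2S (CH2Cl2, 0 °C) should convert the tertiary allylic alcohol into its alkoxysulfonium salt, which bromide displaces in the SN2' sense to give the 13-bromo butenolide F6. CsOAc in DMF at rt would then replace bromide by acetate and bring the route back to 32.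

**Further compounds**

F1 | step 22 | 13-(phenylsulfanyl)-11,13-dihydro derivative of 30 (α-phenylthiomethyl β-hydroxy lactone, C11 epimers) | C/C=C(\C)C(=O)O[C@H]1/C=C(/C)[C@@H](O[Si](C)(C)C(C)(C)C)CC[C@@]2(C)O[C@@H]2[C@H]2OC(=O)C(CSc3ccccc3)[C@]12O
F2 | step 22 | sulfoxide of F1 | C/C=C(\C)C(=O)O[C@H]1/C=C(/C)[C@@H](O[Si](C)(C)C(C)(C)C)CC[C@@]2(C)O[C@@H]2[C@H]2OC(=O)C(CS(=O)c3ccccc3)[C@]12O
F3 | step 16 | trimethylstannyl aldehyde (23 with SnMe3 in place of iodine) | C/C([Sn](C)(C)C)=C/[C@H](OC(=O)/C(C)=C/C)[C@@H](OCc1ccc(OC)cc1)[C@H](OC(=O)C=C)[C@H]1O[C@]1(C)CCC=O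
F4 | step 16 | trimethylstannyl carboxylic acid (C1 acid of F3) | C/C([Sn](C)(C)C)=C/[C@H](OC(=O)/C(C)=C/C)[C@@H](OCc1ccc(OC)cc1)[C@H](OC(=O)C=C)[C@H]1O[C@]1(C)CCC(=O)O
F5 | step 16 | acid chloride of F4 (not isolated) | C/C([Sn](C)(C)C)=C/[C@H](OC(=O)/C(C)=C/C)[C@@H](OCc1ccc(OC)cc1)[C@H](OC(=O)C=C)[C@H]1O[C@]1(C)CCC(=O)Cl
F6 | step 24 | 13-bromo butenolide (32 with bromine in place of the acetoxy group) | C/C=C(\C)C(=O)O[C@H]1/C=C(/C)[C@@H](O[Si](C)(C)C(C)(C)C)CC[C@@]2(C)O[C@@H]2[C@H]2OC(=O)C(CBr)=C12
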